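**Retrosynthetic overview**
1. The strategy rests on one bond: the biaryl bond from C6' of ring B of the upper catechin unit (para to its 3'-OH) to C6 of ring A of the lower unit (the carbon between 5-OH and 7-OH).
2. That bond is cut to a ring B ortho-quinone, electrophilic at C6' (the free end of the enone O=C4'–C5'=C6'), and a phloroglucinol-type ring A nucleophile whose C8 is blocked by bromine.
3. The quinone partner is 3,5,7-tri-O-acetylcatechin (ring A switched off). The nucleophile is 8-bromo-3',4'-O-diphenylmethylene-catechin (catechol masked). Both come from one ketal of (+)-catechin.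
4. No ring is built: rings A, B and C of each unit come intact from (+)-catechin, and the dioxole rings are temporary protection.
5. End game: hydrogenolysis (bromine and ketal off), then acetate methanolysis.

Key step: step 8

Assumption: the target fixes no configuration for the C6'–C6 biaryl axis, so the axis is treated as undefined and any rotamer mixture is taken as the target.

**Route**

Step 1
Reactants: 1 (+)-catechin, (2R,3S)
Product: 2 3',4'-O-diphenylmethylene-(+)-catechin, (2R,3S), with free 3-, 5- and 7-OH
Conditions: Ph2CCl2 (1.5 equiv), Ph2O, 175 °C, 30 min, N2 purge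
Reagents that add atoms: dichlorodiphenylmethane, ClC(Cl)(c1ccccc1)c1ccccc1
Why: Only the vicinal 3',4'-catechol can close a five-membered 2,2-diphenyl-1,3-benzodioxole by double O-alkylation with the gem-dichloride (cyclic ketal formation), whereas the meta-placed 5- and 7-phenols and the 3-OH cannot form a stable cyclic ketal, and no stereocenter is touched.

Step 2
Reactants: 2 3',4'-O-diphenylmethylene-(+)-catechin
Product: 3 3,5,7-tri-O-acetyl-3',4'-O-diphenylmethylene-(+)-catechin, (2R,3S)
Conditions: Ac2O, pyridine, DMAP (cat.), 0 °C to rt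
Reagents that add atoms: acetic anhydride, CC(=O)OC(C)=O
Why: Pyridine/DMAP-catalysed O-acylation esterifies both phenols and the secondary alcohol, and the aryl acetates make ring A too electron-poor to act later as a carbon nucleophile towards a quinone.

Step 3
Reactants: 3 3,5,7-tri-O-acetyl-3',4'-O-diphenylmethylene-(+)-catechin
Product: 4 3,5,7-tri-O-acetyl-(+)-catechin, (2R,3S), with free 3',4'-catechol
Conditions: H2 (1 atm), Pd(OH)2/C, THF/EtOAc, rt
Reagents that add atoms: none
Why: Catalytic hydrogenolysis cleaves the doubly benzylic C–O bonds of the diphenylmethylene ketal to release the catechol and diphenylmethane under neutral, alcohol-free conditions that leave the acetates, the chroman ether and both stereocenters untouched.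

Step 4
Reactants: 2 3',4'-O-diphenylmethylene-(+)-catechin
Product: 5 5,7-bis-O-(tert-butyldimethylsilyl)-3',4'-O-diphenylmethylene-(+)-catechin, (2R,3S), with free 3-OH
Conditions: TBSCl (2.4 equiv), imidazole, DMF, 0 °C to rt
Reagents that add atoms: tert-butyldimethylsilyl chloride, CC(C)(C)[Si](C)(C)Cl
Why: Imidazole-mediated silylation is fast on the two phenols and slow on the hindered secondary 3-OH, so a small excess of TBSCl should give the 5,7-bis(silyl) ether chemoselectively.

Step 5
Reactants: 5 5,7-bis-O-TBS-3',4'-O-diphenylmethylene-(+)-catechin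
Product: 6 8-bromo-5,7-bis-O-TBS-3',4'-O-diphenylmethylene-(+)-catechin, (2R,3S)
Conditions: NBS (1.0 equiv), CH2Cl2, −78 °C to 0 °C, dark
Reagents that add atoms: N-bromosuccinimide, O=C1CCC(=O)N1Br
Why: Electrophilic aromatic bromination of the 5,7-di-O-protected ring A by NBS should go to C8, the position flanked by only one bulky silyloxy group and the ring oxygen and the one found for 5,7-di-O-protected flavan-3-ols, while one equivalent at low temperature spares the less activated benzodioxole ring; the site is to be confirmed by HMBC before use.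

Step 6
Reactants: 6 8-bromo-5,7-bis-O-TBS-3',4'-O-diphenylmethylene-(+)-catechin
Product: 7 8-bromo-3',4'-O-diphenylmethylene-(+)-catechin, (2R,3S), with free 3-, 5- and 7-OH
Conditions: TBAF (2.2 equiv), AcOH (2.5 equiv), THF, 0 °C
Reagents that add atoms: none
Why: Fluoride-induced desilylation cleaves the aryl Si–O bonds within minutes, and the acetic acid buffer keeps the liberated bromophloroglucinol phenols protonated so that the aryl bromide, the ketal and C2 are not put at risk.

Step 7
Reactants: 4 3,5,7-tri-O-acetyl-(+)-catechin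
Product: 8 ring B ortho-quinone of 3,5,7-tri-O-acetyl-(+)-catechin, (2R,3S), obtained as a cold filtered solution and used at once
Conditions: Ag2O (3 equiv), Na2SO4, dry acetone, −20 °C, dark, 15 min; cold filtration through Celite under Ar
Reagents that add atoms: none
Why: Ag2O is a heterogeneous two-electron oxidant for catechols (classical ortho-quinone preparation) in a dry, non-nucleophilic medium, so the acetylated ring A, the esters and the stereocenters stay untouched and the silver-free filtrate can be used before the quinone tautomerises to a quinone methide.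

Step 8
Reactants: 7 8-bromo-3',4'-O-diphenylmethylene-(+)-catechin; 8 ring B ortho-quinone of 3,5,7-tri-O-acetyl-(+)-catechin
Product: 10 protected 6'→6 biaryl dimer (upper unit 3,5,7-tri-O-acetyl with restored 3',4'-catechol; lower unit 8-bromo-3',4'-O-diphenylmethylene with free 3-, 5-, 7-OH; both units 2R,3S), via ring B hydroxydienone adduct 9 (not isolated)
Conditions: 7 (3 equiv), acetone/0.1 M aq. NaOAc–AcOH buffer (pH 5) 2:1, 0 °C, Ar; 8 in acetone added dropwise over 1 h; then aq. ascorbic acid; excess 7 recovered
Reagents that add atoms: none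
Why: C6 of ring A of 7, the carbon ortho to both free phenols, adds in a Michael (1,4) sense to the enone O=C4'–C5'=C6' of quinone 8 at C6', ring A rearomatises by loss of the C6 proton to give the hydroxydienone 9, and enolisation of 9 restores the catechol of 10. The closest known reaction type is the oxidative dimerisation of catechin to biaryl-linked dehydrodicatechins, where a flavan ring A attacks a ring B ortho-quinone at C6'. No ring is closed and no stereocenter is created: the four stereocenters are carried unchanged from (+)-catechin and the new biaryl axis is not a defined stereo-element of the target. The roles of the partners are fixed by the substrates, since the acetates make ring A of 8 too electron-poor to self-couple and the ketal of 7 leaves it no catechol that 8 could oxidise. Site selectivity is needed on both rings: the C8 bromine leaves C6 as the only open ring A carbon, and carbon nucleophiles choose the unsubstituted enone terminus C6' of a 4-alkyl ortho-quinone rather than C2' or C5'. Because the arylated product catechol is more easily oxidised than 4, the quinone is added slowly to an excess of 7 at 0 °C in weakly acidic medium (which also suppresses quinone methide formation and C2 epimerisation) and any remainder is reduced with ascorbic acid.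

Step 9
Reactants: 10 protected 6'→6 biaryl dimer
Product: 11 upper-unit 3,5,7-tri-O-acetate of the target (lower unit fully deprotected, C8–H; both units 2R,3S)
Conditions: H2 (1 atm), Pd(OH)2/C, Et3N (1.2 equiv), degassed THF, rt; filtration under Ar
Reagents that add atoms: none
Why: Palladium-catalysed hydrogenolysis removes the blocking bromine (hydrodehalogenation, the HBr being taken up by Et3N) and the diphenylmethylene ketal in one operation, and in methanol-free THF it should not affect the acetates, the biaryl bond or the stereocenters.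

Step 10
Reactants: 11 upper-unit 3,5,7-tri-O-acetate of the target
Product: 12 target CNP0125771.1, (2R,3S) in both flavan units
Conditions: K2CO3 (4 equiv), degassed MeOH/THF, Ar, 0 °C to rt; quench at 0 °C with Amberlite IR-120 (H+ form); Sephadex LH-20 or reversed-phase purification
Reagents that add atoms: none
Why: Base-mediated transesterification (methanolysis) cleaves the two aryl acetates quickly and the secondary 3-O-acetate more slowly, and exclusion of oxygen, low temperature and an acidic quench should protect the polyphenol from autoxidation and from C2 epimerisation.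

**Compound list**
1 | (+)-catechin, (2R,3S) | O[C@H]1Cc2c(O)cc(O)cc2O[C@@H]1c1ccc(O)c(O)c1 | starting material
2 | 3',4'-O-diphenylmethylene-(+)-catechin | O[C@H]1Cc2c(O)cc(O)cc2O[C@@H]1c1ccc2OC(c3ccccc3)(c3ccccc3)Oc2c1 | intermediate
3 | 3,5,7-tri-O-acetyl-3',4'-O-diphenylmethylene-(+)-catechin | CC(=O)O[C@H]1Cc2c(OC(C)=O)cc(OC(C)=O)cc2O[C@@H]1c1ccc2OC(c3ccccc3)(c3ccccc3)Oc2c1 | intermediate
4 | 3,5,7-tri-O-acetyl-(+)-catechin with free catechol | CC(=O)O[C@H]1Cc2c(OC(C)=O)cc(OC(C)=O)cc2O[C@@H]1c1ccc(O)c(O)c1 | intermediate
5 | 5,7-bis-O-TBS-3',4'-O-diphenylmethylene-(+)-catechin | O[C@H]1Cc2c(O[Si](C)(C)C(C)(C)C)cc(O[Si](C)(C)C(C)(C)C)cc2O[C@@H]1c1ccc2OC(c3ccccc3)(c3ccccc3)Oc2c1 | intermediate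
6 | 8-bromo-5,7-bis-O-TBS-3',4'-O-diphenylmethylene-(+)-catechin | O[C@H]1Cc2c(O[Si](C)(C)C(C)(C)C)cc(O[Si](C)(C)C(C)(C)C)c(Br)c2O[C@@H]1c1ccc2OC(c3ccccc3)(c3ccccc3)Oc2c1 | intermediate
7 | 8-bromo-3',4'-O-diphenylmethylene-(+)-catechin | O[C@H]1Cc2c(O)cc(O)c(Br)c2O[C@@H]1c1ccc2OC(c3ccccc3)(c3ccccc3)Oc2c1 | intermediate
8 | ring B ortho-quinone of 3,5,7-tri-O-acetyl-(+)-catechin | CC(=O)O[C@H]1Cc2c(OC(C)=O)cc(OC(C)=O)cc2O[C@@H]1C1=CC(=O)C(=O)C=C1 | intermediate
9 | ring B hydroxydienone adduct (C6' sp3, either configuration) | CC(=O)Oc1cc(OC(C)=O)c2c(c1)O[C@H](C1=CC(=O)C(O)=CC1c1c(O)c(Br)c3c(c1O)C[C@H](O)[C@@H](c1ccc4OC(c5ccccc5)(c5ccccc5)Oc4c1)O3)[C@@H](OC(C)=O)C2 | intermediate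
10 | protected 6'→6 biaryl dimer (upper triacetate with free catechol, lower 8-bromo ketal) | CC(=O)Oc1cc(OC(C)=O)c2c(c1)O[C@H](c1cc(O)c(O)cc1-c1c(O)c(Br)c3c(c1O)C[C@H](O)[C@@H](c1ccc4OC(c5ccccc5)(c5ccccc5)Oc4c1)O3)[C@@H](OC(C)=O)C2 | intermediate
11 | upper-unit 3,5,7-tri-O-acetate of the target | CC(=O)Oc1cc(OC(C)=O)c2c(c1)O[C@H](c1cc(O)c(O)cc1-c1c(O)cc3c(c1O)C[C@H](O)[C@@H](c1ccc(O)c(O)c1)O3)[C@@H](OC(C)=O)C2 | intermediate
12 | CNP0125771.1 | Oc1cc(O)c2c(c1)O[C@H](c1cc(O)c(O)cc1-c1c(O)cc3c(c1O)C[C@H](O)[C@@H](c1ccc(O)c(O)c1)O3)[C@@H](O)C2 | target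

**Totals and risks**

Total step count: 10. Longest linear sequence: 7 steps from (+)-catechin (steps 1, 2, 3, 7, 8, 9, 10, or equally steps 1, 4, 5, 6, 8, 9, 10).

Steps most likely to fail:

1. Step 8 (cross-coupling). Three processes threaten it:
   - redox exchange, in which the product catechol reduces remaining quinone and is itself oxidised, followed by intramolecular phenol addition or further coupling;
   - competing attack at C2' or through a phenolic oxygen;
   - tautomerisation of the quinone to a quinone methide, with loss of C2 configuration.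

   Fallback: the same C6'–C6 bond is made by Suzuki–Miyaura coupling, setting out from compounds 3 and 7 and coming back to the route at compound 11. Compound 3 is brominated on ring B with NBS in DMF; ring A is deactivated by its acetates, so substitution should fall para to O3', giving 6'-bromo-3,5,7-tri-O-acetyl-3',4'-O-diphenylmethylene-catechin F1. Miyaura borylation (B2pin2, Pd(dppf)Cl2, KOAc, dioxane, 85 °C) converts it into the 6'-pinacolboronate F2. Compound 7 is iodinated at its only open ring A carbon (NIS, MeCN, 0 °C) to 8-bromo-6-iodo-3',4'-O-diphenylmethylene-catechin F3, and its two phenols are benzylated (BnBr, K2CO3, DMF) to give the 5,7-di-O-benzyl ether F4. Coupling of F2 with F4 (Pd(OAc)2, SPhos, anhydrous K3PO4, toluene, 90 °C), selective for C–I over C–Br, should give the fully protected dimer F5. Hydrogenolysis (H2, Pd(OH)2/C, Et3N, THF) then removes the benzyl ethers, both ketals and the bromine to deliver compound 11.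

2. Step 10 (acetate methanolysis). The phenoxides formed under base may open ring C to a quinone methide and reclose with epimerisation at C2, and they may autoxidise.

   Fallback: the ester cleavage is moved ahead of the hydrogenolysis and run under acid, setting out from compound 10 and coming back at compound 12. Anhydrous HCl in degassed MeOH (about 1 M, rt) transesterifies the three acetates to give the 8-bromo ketal dimer with all acetates removed F6. Any concurrent loss of bromine or ketal is harmless, because both are removed next. Hydrogenolysis (H2, Pd(OH)2/C, Et3N 1.1 equiv, THF/MeOH) then gives compound 12 under near-neutral conditions.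

3. Step 5 (bromination). Bromination may not be confined to C8: attack at C6 or on the benzodioxole ring, or over-bromination, would misdirect the later coupling.

   Fallback: ring A is protected as alkyl ethers, the class for which C8 monobromination is established, setting out from compound 2 and coming back at compound 7. MOMCl with K2CO3 in acetone alkylates the two phenols only, giving 5,7-bis-O-methoxymethyl-3',4'-O-diphenylmethylene-catechin F7. NBS in CH2Cl2 at −78 °C gives its 8-bromo derivative F8. Dilute HCl in MeOH/THF at rt removes the two acetals, the diphenylmethylene ketal being the more robust towards dilute acid, and returns compound 7.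

**Further compounds**
F1 | step 8 | 6'-bromo-3,5,7-tri-O-acetyl-3',4'-O-diphenylmethylene-catechin | CC(=O)O[C@H]1Cc2c(OC(C)=O)cc(OC(C)=O)cc2O[C@@H]1c1c(Br)cc2OC(c3ccccc3)(c3ccccc3)Oc2c1
F2 | step 8 | 6'-(pinacolboronate) of 3,5,7-tri-O-acetyl-3',4'-O-diphenylmethylene-catechin | CC(=O)O[C@H]1Cc2c(OC(C)=O)cc(OC(C)=O)cc2O[C@@H]1c1c(B3OC(C)(C)C(C)(C)O3)cc2OC(c3ccccc3)(c3ccccc3)Oc2c1
F3 | step 8 | 8-bromo-6-iodo-3',4'-O-diphenylmethylene-catechin | O[C@H]1Cc2c(O)c(I)c(O)c(Br)c2O[C@@H]1c1ccc2OC(c3ccccc3)(c3ccccc3)Oc2c1
F4 | step 8 | 5,7-di-O-benzyl-8-bromo-6-iodo-3',4'-O-diphenylmethylene-catechin | O[C@H]1Cc2c(OCc3ccccc3)c(I)c(OCc3ccccc3)c(Br)c2O[C@@H]1c1ccc2OC(c3ccccc3)(c3ccccc3)Oc2c1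
F5 | step 8 | fully protected 6'→6 dimer (upper triacetate ketal, lower 5,7-di-O-benzyl-8-bromo ketal) | CC(=O)Oc1cc(OC(C)=O)c2c(c1)O[C@H](c1cc3OC(c4ccccc4)(c4ccccc4)Oc3cc1-c1c(OCc3ccccc3)c(Br)c3c(c1OCc1ccccc1)C[C@H](O)[C@@H](c1ccc4OC(c5ccccc5)(c5ccccc5)Oc4c1)O3)[C@@H](OC(C)=O)C2
F6 | step 10 | 8-bromo ketal dimer with all acetates removed | Oc1cc(O)c2c(c1)O[C@H](c1cc(O)c(O)cc1-c1c(O)c(Br)c3c(c1O)C[C@H](O)[C@@H](c1ccc4OC(c5ccccc5)(c5ccccc5)Oc4c1)O3)[C@@H](O)C2
F7 | step 5 | 5,7-bis-O-methoxymethyl-3',4'-O-diphenylmethylene-catechin | O[C@H]1Cc2c(OCOC)cc(OCOC)cc2O[C@@H]1c1ccc2OC(c3ccccc3)(c3ccccc3)Oc2c1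
F8 | step 5 | 8-bromo-5,7-bis-O-methoxymethyl-3',4'-O-diphenylmethylene-catechin | O[C@H]1Cc2c(OCOC)cc(OCOC)c(Br)c2O[C@@H]1c1ccc2OC(c3ccccc3)(c3ccccc3)Oc2c1
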